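**Retrosynthetic overview**
1. The target is the ring-opened (hydrated) form of an 8-hydroxy-6-methoxy-3-alkylisocoumarin, so the last step is saponification of that enol lactone.
2. Key step: the aryl–CH2 bond is made by carboxylate-directed C–H acylmethylation of unprotected 4-methoxysalicylic acid with a β-keto sulfoxonium ylide (carbene surrogate) under Cp*Rh catalysis. This replaces the usual lateral lithiation of a protected orsellinate or a halide/alkyne coupling, and needs no protecting groups.
3. The ylide comes in one step from 12-dodecanolide and dimethylsulfoxonium methylide; the lactone supplies C2'–C13' and the free terminal OH.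
4. Ring order: the benzene ring is purchased; the only ring formed is the lactone ring of the isocoumarin, closed in step 2 (which gives a neutral, easily purified intermediate) and opened again in step 3.

Assumption: the target has no stereocentre (it is achiral), so "single enantiomer" is taken to mean the compound exactly as drawn.

**Step 1**
Reactants: 1 oxacyclotridecan-2-one (12-dodecanolide)
Product: 2 1-[dimethyl(oxo)-λ6-sulfanylidene]-13-hydroxytridecan-2-one
Conditions: Me3S(O)I (3 equiv), KOtBu (3 equiv), THF, reflux, 2 h; then 1, THF, 65 °C, 4 h; aqueous work-up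
Reagents that add atoms: trimethylsulfoxonium iodide, C[S+](C)(C)=O.[I-] (acts as dimethylsulfoxonium methylide, C=S(C)(C)=O)
Why: Corey–Chaykovsky-type acyl substitution, in which the methylide adds to the unstrained macrolactone carbonyl with ring opening to the C13 alcohol, and the carbonyl-stabilised ylide formed does not add a second time, so the hydroxy keto ylide is obtained without protecting the alcohol.

**Step 2**
Reactants: 2 1-[dimethyl(oxo)-λ6-sulfanylidene]-13-hydroxytridecan-2-one; 3 2-hydroxy-4-methoxybenzoic acid (1.5 equiv)
Product: 5 8-hydroxy-3-(11-hydroxyundecyl)-6-methoxy-1H-isochromen-1-one, via open-chain keto acid 4 (not isolated)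
Conditions: [Cp*Rh(MeCN)3](SbF6)2 (5 mol %), NaOAc (25 mol %), PivOH (0.5 equiv), HFIP, 90 °C, 16 h
Reagents that add atoms: none
Why: Carboxylate-directed C–H activation followed by carbene migratory insertion on trivalent rhodium, in which the carboxylate of 3 delivers the metal to the only free ortho C–H (C6), the ylide loses DMSO on rhodium to give a carbene that inserts into the Rh–aryl bond, protodemetalation releases keto acid 4, and 4 cyclodehydrates under the hot acidic conditions to isocoumarin 5; this annulation is an established reaction class for benzoic acids with sulfoxonium ylides, although untested on a free salicylic acid.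

**Step 3**
Reactants: 5 8-hydroxy-3-(11-hydroxyundecyl)-6-methoxy-1H-isochromen-1-one
Product: 4 2-hydroxy-6-(13-hydroxy-2-oxotridecyl)-4-methoxybenzoic acid
Conditions: LiOH·H2O (5 equiv), THF/H2O 2:1, 50 °C, 6 h; then 1 M HCl, 0 °C, to pH 2–3; EtOAc extraction, evaporation below 30 °C
Reagents that add atoms: lithium hydroxide, [Li+].[OH-]; water, O
Why: Saponification of the enol lactone, in which hydroxide attacks the lactone carbonyl and the ring oxygen leaves as the enolate of the benzyl ketone, and cold acidification protonates the carboxylate without re-closing or decarboxylating the acid; no stereocentre is involved.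

**Compound list**
1 | oxacyclotridecan-2-one (12-dodecanolide) | O=C1CCCCCCCCCCCO1 | starting material
2 | 1-[dimethyl(oxo)-λ6-sulfanylidene]-13-hydroxytridecan-2-one | OCCCCCCCCCCCC(=O)C=S(C)(C)=O | intermediate
3 | 2-hydroxy-4-methoxybenzoic acid | COc1ccc(C(=O)O)c(O)c1 | starting material
4 | 2-hydroxy-6-(13-hydroxy-2-oxotridecyl)-4-methoxybenzoic acid | COc1cc(O)c(C(=O)O)c(CC(=O)CCCCCCCCCCCO)c1 | target (also the non-isolated intermediate of step 2)
5 | 8-hydroxy-3-(11-hydroxyundecyl)-6-methoxy-1H-isochromen-1-one | COc1cc(O)c2c(c1)C=C(CCCCCCCCCCCO)OC2=O | intermediate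

**Totals**
Total step count: 3. Longest linear sequence: 3 steps (1 → 2 → 5 → 4).

**Steps most likely to fail, with fallbacks**

Step 2 is the riskiest. The free salicylic acid may bind rhodium as a chelate, or may protonate the ylide so that the carboxylate is O-alkylated to an acyloxy ketone instead of undergoing C–H insertion. The fallback drops C–H activation for lateral lithiation; it sets out from lactone 1 and comes back at 5. Purchased methyl 2,4-dimethoxy-6-methylbenzoate F1 is deprotonated at the benzylic methyl with LiN(iPr)2 (2.2 equiv, THF, −78 °C) and acylated by 1 with ring opening, giving methyl 2-(13-hydroxy-2-oxotridecyl)-4,6-dimethoxybenzoate F2. TsOH·H2O in toluene at 90 °C closes F2, with loss of methanol, to 3-(11-hydroxyundecyl)-6,8-dimethoxy-1H-isochromen-1-one F3. BCl3 (3 equiv, CH2Cl2, −78 to 0 °C) then cleaves only the methyl ether chelated to the lactone carbonyl and gives 5.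

Step 3 is next. On acidification the keto acid may re-close to 5, or the electron-rich salicylic acid may decarboxylate. The fallback releases the acid under neutral conditions; it sets out from 5 and comes back at 4. BnONa (from NaH in BnOH/THF, 50 °C) opens the enol lactone to benzyl 2-hydroxy-6-(13-hydroxy-2-oxotridecyl)-4-methoxybenzoate F4. Hydrogenolysis (H2, 1 atm, 10% Pd/C, EtOAc, room temperature) then gives 4 with no acid or base present.

Step 1 is third. The unactivated macrolactone may react sluggishly or oligomerise through the liberated alkoxide. The fallback activates the acyl group before the ylide is introduced; it sets out from 1 and comes back at 2. Me2AlSPh (from AlMe3 and PhSH, CH2Cl2, 0 °C to room temperature) opens 1 to S-phenyl 12-hydroxydodecanethioate F5. This thioester reacts with dimethylsulfoxonium methylide (Me3S(O)I, KOtBu, THF, 0 °C to room temperature) to give 2.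

**Further compounds**
F1 | step 2 | methyl 2,4-dimethoxy-6-methylbenzoate (purchased) | COC(=O)c1c(C)cc(OC)cc1OC
F2 | step 2 | methyl 2-(13-hydroxy-2-oxotridecyl)-4,6-dimethoxybenzoate | COC(=O)c1c(CC(=O)CCCCCCCCCCCO)cc(OC)cc1OC
F3 | step 2 | 3-(11-hydroxyundecyl)-6,8-dimethoxy-1H-isochromen-1-one | COc1cc(OC)c2c(c1)C=C(CCCCCCCCCCCO)OC2=O
F4 | step 3 | benzyl 2-hydroxy-6-(13-hydroxy-2-oxotridecyl)-4-methoxybenzoate | COc1cc(O)c(C(=O)OCc2ccccc2)c(CC(=O)CCCCCCCCCCCO)c1
F5 | step 1 | S-phenyl 12-hydroxydodecanethioate | OCCCCCCCCCCCC(=O)Sc1ccccc1
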